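## Retrosynthetic overview

1. The target comes from the fully assembled bicycle by one fluoride step that removes a silyl ether and a 2-silylethyl ester; there is no late redox or olefination.
2. Rings A and B are formed together in the penultimate step by a hydrogen-atom-transfer (HAT) initiated radical–polar crossover bicyclisation of an acyclic tetraene. Ring A closes first (C4–C5), then ring B (C9–C10). An allylsilane terminator gives the 8(17)-methylidene, and the single C2 silyloxy stereocentre controls C5, C9 and C10.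
3. The acyclic tetraene comes from a Negishi coupling of a C1–C12 alkylzinc with a (Z)-3-iodo-4-acetoxybutenoate, which fixes the 13E alkene.
4. The C1–C12 chain is grown linearly. Zirconium-catalysed methylalumination of a terminal alkyne with ethylene oxide capture gives the E C5=C10 alkene. One round of 2,3-dihydrofuran lithiation, alkylation and nickel-catalysed Grignard ring opening gives the (Z)-allylsilane at C8=C9.
5. The chirality source is (R)-epichlorohydrin (C1–C3), opened first by isopropenylmagnesium bromide and, after reclosure, by lithium acetylide.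

Assumption: labdane numbering (C1–C20) is used for positions; 4-hydroxybut-2-ynoic acid is taken as a catalogue compound; the first-choice route deliberately avoided is a preformed (chiral-pool or annulation-derived) decalin with late side-chain olefination.

## Route

Step 1
Reactants: 1 (R)-epichlorohydrin
Product: 2 (2R)-1-chloro-4-methylpent-4-en-2-ol
Conditions: isopropenylmagnesium bromide, CuI (10 mol %), THF, −40 to −20 °C; H2O work-up
Reagents that add atoms: isopropenylmagnesium bromide CC(=C)[Mg]Br
Why: Copper-catalysed Grignard opening of the epoxide (SN2 at the unsubstituted ring carbon) leaves the C–O stereocentre of 1 untouched, so the carbinol that becomes C2 is delivered as the (R)-chlorohydrin.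

Step 2
Reactants: 2 (2R)-1-chloro-4-methylpent-4-en-2-ol
Product: 3 (2R)-2-(2-methylprop-2-en-1-yl)oxirane
Conditions: NaOH (powder), Et2O, 0 °C to rt; distil
Reagents that add atoms: none
Why: Intramolecular Williamson etherification (alkoxide displaces the primary chloride) closes the new epoxide without breaking any bond at the stereocentre.

Step 3
Reactants: 3 (2R)-2-(2-methylprop-2-en-1-yl)oxirane
Product: 4 (4R)-2-methylhept-1-en-6-yn-4-ol
Conditions: LiC≡CH·H2NCH2CH2NH2 (lithium acetylide–ethylenediamine complex, 1.5 equiv), DMSO, 0 °C to rt; H2O work-up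
Reagents that add atoms: lithium acetylide–ethylenediamine complex [Li]C#C.NCCN
Why: Epoxide alkynylation, an SN2 opening of the terminal epoxide by the acetylide at the unsubstituted carbon, forms the C1–C10 bond and keeps the (R)-carbinol intact.

Step 4
Reactants: 4 (4R)-2-methylhept-1-en-6-yn-4-ol
Product: 5 tert-butyldimethyl{[(4R)-2-methylhept-1-en-6-yn-4-yl]oxy}silane
Conditions: TBSCl, imidazole, DMF, rt
Reagents that add atoms: tert-butyldimethylsilyl chloride CC(C)(C)[Si](C)(C)Cl
Why: Standard imidazole-mediated silylation of a secondary alcohol gives a bulky, non-participating ether that tolerates the organometallic steps and later sits equatorial to steer the cyclisation.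

Step 5
Reactants: 5 tert-butyldimethyl{[(4R)-2-methylhept-1-en-6-yn-4-yl]oxy}silane
Product: 8 (3E,6R)-6-[(tert-butyldimethylsilyl)oxy]-4,8-dimethylnona-3,8-dien-1-ol, via alkenylalane 6 (not isolated), via alkenylalanate 7 (not isolated)
Conditions: Me3Al (2.2 equiv), Cp2ZrCl2 (20 mol %), CH2Cl2, 0 °C to rt; remove volatiles; hexane/THF, n-BuLi (1.1 equiv), −78 to 0 °C; ethylene oxide (3 equiv), 0 °C to rt; aq potassium sodium tartrate
Reagents that add atoms: trimethylaluminium C[Al](C)C; ethylene oxide C1CO1
Why: Negishi zirconium-catalysed carboalumination adds methyl and aluminium syn across the terminal alkyne with aluminium at the terminal carbon, and the alkenylalanate made with n-BuLi opens ethylene oxide with retention at the alkenyl carbon, so the C5=C10 alkene is formed as the E isomer only.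

Step 6
Reactants: 8 (3E,6R)-6-[(tert-butyldimethylsilyl)oxy]-4,8-dimethylnona-3,8-dien-1-ol
Product: 9 tert-butyl{[(4R,6E)-9-iodo-2,6-dimethylnona-1,6-dien-4-yl]oxy}dimethylsilane
Conditions: PPh3, I2, imidazole (premixed), CH2Cl2, 0 °C
Reagents that add atoms: iodine II
Why: Appel-type iodination converts the primary alcohol by SN2 on its alkoxyphosphonium ion and leaves the silyl ether and both alkenes alone.

Step 7
Reactants: 9 tert-butyl{[(4R,6E)-9-iodo-2,6-dimethylnona-1,6-dien-4-yl]oxy}dimethylsilane; 10 2,3-dihydrofuran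
Product: 12 tert-butyl{[(4R,6E)-9-(4,5-dihydrofuran-2-yl)-2,6-dimethylnona-1,6-dien-4-yl]oxy}dimethylsilane, via lithiated dihydrofuran 11 (not isolated)
Conditions: 10, t-BuLi, THF, −78 to 0 °C; then 9, 0 °C to rt
Reagents that add atoms: none
Why: α-Lithiation of the cyclic enol ether followed by SN2 alkylation with the primary iodide forms the C7–C8 bond and installs the masked trisubstituted alkene.

Step 8
Reactants: 12 tert-butyl{[(4R,6E)-9-(4,5-dihydrofuran-2-yl)-2,6-dimethylnona-1,6-dien-4-yl]oxy}dimethylsilane
Product: 13 (3Z,7E,10R)-10-[(tert-butyldimethylsilyl)oxy]-8,12-dimethyl-4-[(trimethylsilyl)methyl]trideca-3,7,12-trien-1-ol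
Conditions: Me3SiCH2MgCl (3 equiv), NiCl2(PPh3)2 (5 mol %), toluene, 80 °C; H2O work-up
Reagents that add atoms: (trimethylsilyl)methylmagnesium chloride C[Si](C)(C)C[Mg]Cl
Why: Nickel-catalysed coupling of a cyclic enol ether with a Grignard reagent that has no β-hydrogen (Wenkert–Kocienski ring opening) replaces the vinylic C–O bond with retention, which puts CH2SiMe3 cis to the hydroxyethyl arm and so gives the (Z)-allylsilane whose geometry maps onto an equatorial C9 side chain.

Step 9
Reactants: 13 (3Z,7E,10R)-10-[(tert-butyldimethylsilyl)oxy]-8,12-dimethyl-4-[(trimethylsilyl)methyl]trideca-3,7,12-trien-1-ol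
Product: 15 tert-butyl{[(4R,6E,10Z)-13-iodo-2,6-dimethyl-10-[(trimethylsilyl)methyl]trideca-1,6,10-trien-4-yl]oxy}dimethylsilane, via mesylate 14 (not isolated)
Conditions: MsCl, Et3N, CH2Cl2, 0 °C; then NaI, acetone, 50 °C
Reagents that add atoms: sodium iodide [Na+].[I-]
Why: Mesylation followed by Finkelstein displacement (SN2) gives the primary iodide without any electrophilic iodine that would attack the allylsilane.

Step 10
Reactants: 16 4-hydroxybut-2-ynoic acid
Product: 17 4-(acetyloxy)but-2-ynoic acid
Conditions: AcCl (neat), 0 °C to rt; then H2O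
Reagents that add atoms: acetyl chloride CC(=O)Cl
Why: Base-free O-acylation of the primary alcohol with an acid chloride, with any mixed anhydride at the carboxyl group hydrolysed back on aqueous work-up.

Step 11
Reactants: 17 4-(acetyloxy)but-2-ynoic acid
Product: 18 (2Z)-4-(acetyloxy)-3-iodobut-2-enoic acid
Conditions: NaI, AcOH, 70 °C
Reagents that add atoms: sodium iodide [Na+].[I-]
Why: Conjugate hydroiodination of an ynoic acid proceeds by anti addition with iodide at the β-carbon, so iodine ends up cis to the carboxyl group (Z), the geometry needed for the 13E side chain.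

Step 12
Reactants: 18 (2Z)-4-(acetyloxy)-3-iodobut-2-enoic acid
Product: 19 2-(trimethylsilyl)ethyl (2Z)-4-(acetyloxy)-3-iodobut-2-enoate
Conditions: Me3SiCH2CH2OH, DCC, DMAP (5 mol %), CH2Cl2, −20 to 0 °C
Reagents that add atoms: 2-(trimethylsilyl)ethanol C[Si](C)(C)CCO
Why: Steglich esterification at low temperature masks the acid as a fluoride-labile ester without disturbing the vinyl iodide geometry or the acetate.

Step 13
Reactants: 15 tert-butyl{[(4R,6E,10Z)-13-iodo-2,6-dimethyl-10-[(trimethylsilyl)methyl]trideca-1,6,10-trien-4-yl]oxy}dimethylsilane; 19 2-(trimethylsilyl)ethyl (2Z)-4-(acetyloxy)-3-iodobut-2-enoate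
Product: 21 2-(trimethylsilyl)ethyl (2E,6Z,10E,13R)-3-[(acetyloxy)methyl]-13-[(tert-butyldimethylsilyl)oxy]-11,15-dimethyl-7-[(trimethylsilyl)methyl]hexadeca-2,6,10,15-tetraenoate, via alkylzinc iodide 20 (not isolated)
Conditions: Zn dust (activated with BrCH2CH2Br and Me3SiCl), THF/DMA, 40 °C; then 19, Pd2(dba)3 (2.5 mol %), P(2-furyl)3 (10 mol %), rt
Reagents that add atoms: none
Why: Zinc insertion into the primary iodide and Negishi coupling with the Z-iodoenoate go with retention of alkene geometry (oxidative addition of zerovalent palladium to the C–I bond is much faster than ionisation of the allylic acetate), placing the chain cis to the ester, which is the 13E alkene.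

Step 14
Reactants: 21 2-(trimethylsilyl)ethyl (2E,6Z,10E,13R)-3-[(acetyloxy)methyl]-13-[(tert-butyldimethylsilyl)oxy]-11,15-dimethyl-7-[(trimethylsilyl)methyl]hexadeca-2,6,10,15-tetraenoate
Product: 22 2-(trimethylsilyl)ethyl (2E)-3-[(acetyloxy)methyl]-5-[(1R,4aR,7R,8aR)-7-[(tert-butyldimethylsilyl)oxy]-5,5,8a-trimethyl-2-methylidenedecahydronaphthalen-1-yl]pent-2-enoate
Conditions: [N,N'-bis(3,5-di-tert-butylsalicylidene)-1,2-cyclohexanediaminato]cobalt (divalent cobalt, 5 mol %), N-fluoro-2,4,6-trimethylpyridinium triflate (1.2 equiv), (Me2SiH)2O (1.2 equiv), HFIP, 0 °C; aq NaHCO3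
Reagents that add atoms: none
Why: Proposed new method: the cobalt hydride made from the salen complex, the N-fluoropyridinium oxidant and the silane transfers a hydrogen atom selectively to the 1,1-disubstituted terminal alkene, the tertiary C4 radical is oxidised through an alkylcobalt species to a cation equivalent that is captured 6-endo by the C5=C10 alkene and then by the allylsilane (loss of Me3Si+ gives the 8(17)-methylidene, the electron-poor enoate is a spectator) through a chair–chair transition state in which the C2 silyloxy group must be equatorial (an axial one would clash with the C4 and C10 methyls), so the one (R)-carbinol sets C5, C9 and C10 as the trans-decalin with equatorial side chain; the closest known reaction types are cobalt-salen HAT-initiated radical–polar crossover polyene bicyclisations ended by arenes and Lewis-acid cationic polyene cyclisations ended by allylsilanes.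

Step 15
Reactants: 22 2-(trimethylsilyl)ethyl (2E)-3-[(acetyloxy)methyl]-5-[(1R,4aR,7R,8aR)-7-[(tert-butyldimethylsilyl)oxy]-5,5,8a-trimethyl-2-methylidenedecahydronaphthalen-1-yl]pent-2-enoate
Product: 23 (2E)-3-[(acetyloxy)methyl]-5-[(1R,4aR,7R,8aR)-7-hydroxy-5,5,8a-trimethyl-2-methylidenedecahydronaphthalen-1-yl]pent-2-enoic acid
Conditions: TASF [(Me2N)3S+ Me3SiF2−] (3 equiv), DMF, 0 °C to rt; pH 4 aqueous work-up (dilute HCl)
Reagents that add atoms: none
Why: Fluoride-mediated desilylation removes the silyl ether and fragments the 2-silylethyl ester (β-elimination of ethene) under non-hydrolytic, weakly basic conditions that spare the primary acetate and the exocyclic alkene, and no stereocentre is touched.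

## Compound list

1 | (R)-epichlorohydrin, (2R)-2-(chloromethyl)oxirane | ClC[C@H]1CO1 | starting material
2 | (2R)-1-chloro-4-methylpent-4-en-2-ol | ClC[C@H](O)CC(C)=C | intermediate
3 | (2R)-2-(2-methylprop-2-en-1-yl)oxirane | C=C(C)C[C@@H]1CO1 | intermediate
4 | (4R)-2-methylhept-1-en-6-yn-4-ol | C=C(C)C[C@@H](O)CC#C | intermediate
5 | tert-butyldimethyl{[(4R)-2-methylhept-1-en-6-yn-4-yl]oxy}silane | C=C(C)C[C@@H](O[Si](C)(C)C(C)(C)C)CC#C | intermediate
6 | {(1E,4R)-4-[(tert-butyldimethylsilyl)oxy]-2,6-dimethylhepta-1,6-dien-1-yl}dimethylalumane (alkenylalane) | C=C(C)C[C@@H](O[Si](C)(C)C(C)(C)C)C/C(C)=C/[Al](C)C | intermediate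
7 | lithium butyl{(1E,4R)-4-[(tert-butyldimethylsilyl)oxy]-2,6-dimethylhepta-1,6-dien-1-yl}dimethylaluminate (alkenylalanate) | [Li+].C=C(C)C[C@@H](O[Si](C)(C)C(C)(C)C)C/C(C)=C/[Al-](C)(C)CCCC | intermediate
8 | (3E,6R)-6-[(tert-butyldimethylsilyl)oxy]-4,8-dimethylnona-3,8-dien-1-ol | C=C(C)C[C@@H](O[Si](C)(C)C(C)(C)C)C/C(C)=C/CCO | intermediate
9 | tert-butyl{[(4R,6E)-9-iodo-2,6-dimethylnona-1,6-dien-4-yl]oxy}dimethylsilane | C=C(C)C[C@@H](O[Si](C)(C)C(C)(C)C)C/C(C)=C/CCI | intermediate
10 | 2,3-dihydrofuran | C1=COCC1 | starting material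
11 | 5-lithio-2,3-dihydrofuran (lithiated dihydrofuran) | [Li]C1=CCCO1 | intermediate
12 | tert-butyl{[(4R,6E)-9-(4,5-dihydrofuran-2-yl)-2,6-dimethylnona-1,6-dien-4-yl]oxy}dimethylsilane | C=C(C)C[C@@H](O[Si](C)(C)C(C)(C)C)C/C(C)=C/CCC1=CCCO1 | intermediate
13 | (3Z,7E,10R)-10-[(tert-butyldimethylsilyl)oxy]-8,12-dimethyl-4-[(trimethylsilyl)methyl]trideca-3,7,12-trien-1-ol | C=C(C)C[C@@H](O[Si](C)(C)C(C)(C)C)C/C(C)=C/CC/C(C[Si](C)(C)C)=C/CCO | intermediate
14 | (3Z,7E,10R)-10-[(tert-butyldimethylsilyl)oxy]-8,12-dimethyl-4-[(trimethylsilyl)methyl]trideca-3,7,12-trien-1-yl methanesulfonate (mesylate) | C=C(C)C[C@@H](O[Si](C)(C)C(C)(C)C)C/C(C)=C/CC/C(C[Si](C)(C)C)=C/CCOS(C)(=O)=O | intermediate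
15 | tert-butyl{[(4R,6E,10Z)-13-iodo-2,6-dimethyl-10-[(trimethylsilyl)methyl]trideca-1,6,10-trien-4-yl]oxy}dimethylsilane | C=C(C)C[C@@H](O[Si](C)(C)C(C)(C)C)C/C(C)=C/CC/C(C[Si](C)(C)C)=C/CCI | intermediate
16 | 4-hydroxybut-2-ynoic acid | OCC#CC(=O)O | starting material
17 | 4-(acetyloxy)but-2-ynoic acid | CC(=O)OCC#CC(=O)O | intermediate
18 | (2Z)-4-(acetyloxy)-3-iodobut-2-enoic acid | CC(=O)OC/C(I)=C/C(=O)O | intermediate
19 | 2-(trimethylsilyl)ethyl (2Z)-4-(acetyloxy)-3-iodobut-2-enoate | CC(=O)OC/C(I)=C/C(=O)OCC[Si](C)(C)C | intermediate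
20 | {(3Z,7E,10R)-10-[(tert-butyldimethylsilyl)oxy]-8,12-dimethyl-4-[(trimethylsilyl)methyl]trideca-3,7,12-trien-1-yl}zinc iodide (alkylzinc iodide) | C=C(C)C[C@@H](O[Si](C)(C)C(C)(C)C)C/C(C)=C/CC/C(C[Si](C)(C)C)=C/CC[Zn]I | intermediate
21 | 2-(trimethylsilyl)ethyl (2E,6Z,10E,13R)-3-[(acetyloxy)methyl]-13-[(tert-butyldimethylsilyl)oxy]-11,15-dimethyl-7-[(trimethylsilyl)methyl]hexadeca-2,6,10,15-tetraenoate | C=C(C)C[C@@H](O[Si](C)(C)C(C)(C)C)C/C(C)=C/CC/C(C[Si](C)(C)C)=C/CC/C(=C\C(=O)OCC[Si](C)(C)C)COC(C)=O | intermediate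
22 | 2-(trimethylsilyl)ethyl (2E)-3-[(acetyloxy)methyl]-5-[(1R,4aR,7R,8aR)-7-[(tert-butyldimethylsilyl)oxy]-5,5,8a-trimethyl-2-methylidenedecahydronaphthalen-1-yl]pent-2-enoate | C=C1CC[C@@H]2C(C)(C)C[C@@H](O[Si](C)(C)C(C)(C)C)C[C@@]2(C)[C@@H]1CC/C(=C\C(=O)OCC[Si](C)(C)C)COC(C)=O | intermediate
23 | (2E)-3-[(acetyloxy)methyl]-5-[(1R,4aR,7R,8aR)-7-hydroxy-5,5,8a-trimethyl-2-methylidenedecahydronaphthalen-1-yl]pent-2-enoic acid (CNP0292310.2) | C=C1CC[C@@H]2C(C)(C)C[C@@H](O)C[C@@]2(C)[C@@H]1CC/C(=C\C(=O)O)COC(C)=O | target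

## Step count and risks

Total step count: 15. Longest linear sequence: 12 steps (steps 1 to 9, then 13, 14 and 15, from (R)-epichlorohydrin).

The three steps most likely to fail:

Step 14 (HAT-initiated bicyclisation). The risks are hydrogen-atom transfer re-entering at the newly formed exocyclic alkene, which would isomerise it; attack of the N–F oxidant or of acid on the allylsilane before cyclisation; and radical capture by the enoate. Keeping oxidant and silane near 1.2 equivalents and stopping at full conversion limits the first of these. The fallback sets out from 21 and comes back at 22. Markovnikov HAT hydrochlorination of the isopropenyl group alone (TsCl, PhSiH3, catalytic Co(BF4)2·6H2O with a salicylaldimine ligand, EtOH, rt) gives the tertiary chloride F1. Ionisation of this chloride with SnCl4 in CH2Cl2 at −78 °C then starts a purely cationic, allylsilane-terminated bicyclisation to 22 through the same chair–chair arrangement. No metal hydride is present once the decalin and its exocyclic alkene exist.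

Step 5 (methylalumination and ethylene oxide capture). The alkenylalanate may transfer butyl or methyl to ethylene oxide instead of the alkenyl group, and excess Me3Al has to be removed without losing the alkenylalane. The fallback sets out from 3 and comes back at 8, bypassing steps 3 to 5. Commercial pent-3-yn-1-ol is hydrozirconated and iodinated (Cp2Zr(H)Cl, THF; then I2) to (3E)-4-iodopent-3-en-1-ol F2, which is silylated (TBSCl, imidazole) to the silyl ether F3. Iodine–lithium exchange (t-BuLi, Et2O, −78 °C) gives the alkenyllithium F4, which opens 3 with BF3·OEt2 to the secondary alcohol F5 with the E alkene already in place. Silylation gives the bis-silyl ether F6, and PPTS in MeOH removes only the primary silyl group to give 8.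

Step 15 (global fluoride deprotection). The liberated alkoxide or adventitious hydroxide may cleave the primary acetate. The fallback sets out from 22 and comes back at 23. Exhaustive deprotection (TBAF, THF; then K2CO3, MeOH) gives the dihydroxy acid F7, which cannot lactonise because the hydroxymethyl group is trans to the carboxyl group. Lipase-catalysed transesterification (immobilised Candida antarctica lipase B, vinyl acetate, MTBE, rt) then acetylates only the primary allylic alcohol, leaving the ring secondary alcohol and the acid free, to give 23.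

## Further compounds

F1 | step 14 | 2-(trimethylsilyl)ethyl (2E,6Z,10E,13S)-3-[(acetyloxy)methyl]-13-[(tert-butyldimethylsilyl)oxy]-15-chloro-11,15-dimethyl-7-[(trimethylsilyl)methyl]hexadeca-2,6,10-trienoate (tertiary chloride) | CC(C)(Cl)C[C@@H](O[Si](C)(C)C(C)(C)C)C/C(C)=C/CC/C(C[Si](C)(C)C)=C/CC/C(=C\C(=O)OCC[Si](C)(C)C)COC(C)=O
F2 | step 5 | (3E)-4-iodopent-3-en-1-ol | C/C(I)=C\CCO
F3 | step 5 | tert-butyl{[(3E)-4-iodopent-3-en-1-yl]oxy}dimethylsilane (silyl ether) | C/C(I)=C\CCO[Si](C)(C)C(C)(C)C
F4 | step 5 | {(2Z)-5-[(tert-butyldimethylsilyl)oxy]pent-2-en-2-yl}lithium (alkenyllithium) | C/C([Li])=C\CCO[Si](C)(C)C(C)(C)C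
F5 | step 5 | (4R,6E)-9-[(tert-butyldimethylsilyl)oxy]-2,6-dimethylnona-1,6-dien-4-ol (secondary alcohol) | C=C(C)C[C@@H](O)C/C(C)=C/CCO[Si](C)(C)C(C)(C)C
F6 | step 5 | (4R,6E)-4,9-bis[(tert-butyldimethylsilyl)oxy]-2,6-dimethylnona-1,6-diene (bis-silyl ether) | C=C(C)C[C@@H](O[Si](C)(C)C(C)(C)C)C/C(C)=C/CCO[Si](C)(C)C(C)(C)C
F7 | step 15 | (2E)-3-(hydroxymethyl)-5-[(1R,4aR,7R,8aR)-7-hydroxy-5,5,8a-trimethyl-2-methylidenedecahydronaphthalen-1-yl]pent-2-enoic acid (dihydroxy acid) | C=C1CC[C@@H]2C(C)(C)C[C@@H](O)C[C@@]2(C)[C@@H]1CC/C(=C\C(=O)O)CO
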